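**Plan**
- Feature: in the oxirane, the quaternary carbon Cq (bearing the aryl ring and CH2OAc) is the only substituted ring carbon and its ring partner is a bare CH2. The three-membered ring is therefore an aryl acetoxymethyl ketone plus one carbon.
- Cuts: first the two isobutyrate C–O bonds (back to silyl ethers), then the Cq–CH2 and CH2–O bonds of the oxirane (methylene transfer to the ketone C=O), then the aryl–C(=O) bond (arylzinc plus acetoxyacetyl chloride).
- Forward: 4-bromo-3-hydroxybenzoic acid is reduced and bis-silylated, the bromide is converted into the aryl acetoxymethyl ketone, the oxirane (the only ring formed) is closed by asymmetric methylene transfer, and the silyl ethers are exchanged for isobutyrates last.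
- Stereochemistry: the single stereocentre (S at Cq) comes from catalyst-controlled addition of dimethyloxosulfonium methylide to the Si face of the ketone under LaLi3 tris(binaphthoxide) catalysis. No later step touches Cq.

Key step: step 4

Assumption: the (S)-binaphthoxide catalyst is taken to deliver CH2 to the Si face of ketone 7, the same topological face (aryl as the large group, CH2OAc in the place of methyl) that it is expected to attack in aryl methyl ketones; if a first run shows the opposite sense, the (R)-ligand is used with nothing else changed.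

Step 1
Reactants: 1 4-bromo-3-hydroxybenzoic acid
Product: 2 2-bromo-5-(hydroxymethyl)phenol
Conditions: BH3·THF (3 equiv), THF, 0 °C → rt; aq. NH4Cl
Reagents that add atoms: none
Why: Borane reduces the carboxylic acid through its acyloxyborane far faster than it touches anything else here (chemoselective borane reduction of a carboxylic acid), the phenol being held as a borate that is hydrolysed on work-up and the aryl bromide staying intact.

Step 2
Reactants: 2 2-bromo-5-(hydroxymethyl)phenol
Product: 3 tert-butyl{[4-bromo-3-(tert-butyldimethylsilyloxy)phenyl]methoxy}dimethylsilane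
Conditions: TBSCl (2.5 equiv), imidazole (5 equiv), DMF, rt
Reagents that add atoms: tert-butyldimethylsilyl chloride (TBSCl), CC(C)(C)[Si](C)(C)Cl
Why: Imidazole-promoted silylation converts both the phenol and the benzylic alcohol into silyl ethers, which are inert to organolithium, organozinc and sulfur-ylide reagents, cannot acylate the ylide as aryl esters would, and are both removable by fluoride at the end.

Step 3
Reactants: 3 tert-butyl{[4-bromo-3-(tert-butyldimethylsilyloxy)phenyl]methoxy}dimethylsilane; 4 acetoxyacetyl chloride
Product: 7 2-{2-[(tert-butyldimethylsilyl)oxy]-4-{[(tert-butyldimethylsilyl)oxy]methyl}phenyl}-2-oxoethyl acetate, via aryllithium 5 (not isolated), via arylzinc chloride 6 (not isolated)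
Conditions: t-BuLi (2.0 equiv), Et2O, −78 °C; ZnCl2 (1.1 equiv, THF), −78 → 0 °C; 4 (1.2 equiv), Pd(PPh3)4 (5 mol %), 0 °C → rt
Reagents that add atoms: none
Why: Bromine–lithium exchange in Et2O at −78 °C should outrun O→C silyl migration in the ortho-lithiated silyl ether, immediate transmetalation gives an arylzinc chloride that no longer rearranges and tolerates the acetate, and zerovalent palladium then joins it to the acyl chloride carbon of 4 (Negishi acylation) without touching the ester.

Step 4
Reactants: 7 2-{2-[(tert-butyldimethylsilyl)oxy]-4-{[(tert-butyldimethylsilyl)oxy]methyl}phenyl}-2-oxoethyl acetate; 8 trimethylsulfoxonium iodide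
Product: 11 [(2S)-2-{2-[(tert-butyldimethylsilyl)oxy]-4-{[(tert-butyldimethylsilyl)oxy]methyl}phenyl}oxiran-2-yl]methyl acetate, via dimethyloxosulfonium methylide 9 (not isolated), via sulfoxonium betaine 10 (not isolated)
Conditions: 8, NaH, THF, reflux, filtered; ylide solution (1.2 equiv) added to 7, LaLi3[(S)-1,1'-binaphthalene-2,2'-diolate]3 (5–10 mol %), (2,4,6-(MeO)3C6H2)3P=O (5–10 mol %), 5 Å MS, THF, rt
Reagents that add atoms: none
Why: The ylide carbon adds to the ketone carbonyl of 7, which is bound to the trivalent lanthanum centre while a lithium binaphthoxide site holds the ylide S=O oxygen, and the betaine alkoxide then expels dimethyl sulfoxide from the neighbouring CH2, so the ring oxygen is the former carbonyl oxygen and Cq never becomes cationic. The closest known reaction is the LaLi3 tris(binaphthoxide)/phosphine oxide-catalysed asymmetric Corey–Chaykovsky epoxidation of aryl methyl ketones to 2,2-disubstituted terminal oxiranes. The oxirane closes by 3-exo-tet displacement at the sulfoxonium-bearing methylene. The single stereocentre Cq is set by the chiral catalyst, which has to deliver CH2 to the Si face of the carbonyl (priority O > CH2OAc > aryl) to give the (S)-oxirane. The step needs enantioface selection and chemoselection for the ketone over the acetate and the silyl ethers; the first rests on the contrast between the twisted ortho-silyloxyaryl group and the slim CH2OAc arm, whose ester carbonyl can offer lithium a second contact, and the second on Lewis-acid activation of the ketone, a small excess of ylide at room temperature and the absence of any aryl ester.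

Step 5
Reactants: 11 [(2S)-2-{2-[(tert-butyldimethylsilyl)oxy]-4-{[(tert-butyldimethylsilyl)oxy]methyl}phenyl}oxiran-2-yl]methyl acetate; 12 isobutyric anhydride
Product: 13 {4-[(2S)-2-(acetoxymethyl)oxiran-2-yl]-3-(2-methylpropanoyloxy)phenyl}methyl 2-methylpropanoate
Conditions: 12 (6 equiv), Bu4NF (1 M in THF, 2.5 equiv, added slowly), THF, −20 → 0 °C
Reagents that add atoms: none
Why: Fluoride cleaves the aryl O–Si bond first and then the benzylic O–Si bond, and each oxyanion is acylated at once by the excess anhydride (fluoride-promoted one-pot exchange of silyl ethers for esters), so the ortho-phenoxide should not persist long enough to open the neighbouring oxirane and neither the acetate nor Cq is touched.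

**Compound list**
1 | 4-bromo-3-hydroxybenzoic acid | OC(=O)c1ccc(Br)c(O)c1 | starting material
2 | 2-bromo-5-(hydroxymethyl)phenol | OCc1ccc(Br)c(O)c1 | intermediate
3 | tert-butyl{[4-bromo-3-(tert-butyldimethylsilyloxy)phenyl]methoxy}dimethylsilane | CC(C)(C)[Si](C)(C)OCc1ccc(Br)c(O[Si](C)(C)C(C)(C)C)c1 | intermediate
4 | acetoxyacetyl chloride | CC(=O)OCC(=O)Cl | starting material
5 | aryllithium: {2-[(tert-butyldimethylsilyl)oxy]-4-{[(tert-butyldimethylsilyl)oxy]methyl}phenyl}lithium | CC(C)(C)[Si](C)(C)OCc1ccc([Li])c(O[Si](C)(C)C(C)(C)C)c1 | intermediate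
6 | arylzinc chloride: {2-[(tert-butyldimethylsilyl)oxy]-4-{[(tert-butyldimethylsilyl)oxy]methyl}phenyl}zinc chloride | CC(C)(C)[Si](C)(C)OCc1ccc([Zn]Cl)c(O[Si](C)(C)C(C)(C)C)c1 | intermediate
7 | 2-{2-[(tert-butyldimethylsilyl)oxy]-4-{[(tert-butyldimethylsilyl)oxy]methyl}phenyl}-2-oxoethyl acetate | CC(=O)OCC(=O)c1ccc(CO[Si](C)(C)C(C)(C)C)cc1O[Si](C)(C)C(C)(C)C | intermediate
8 | trimethylsulfoxonium iodide | C[S+](C)(C)=O.[I-] | starting material
9 | dimethyloxosulfonium methylide | C[S+](C)(=O)[CH2-] | intermediate
10 | sulfoxonium betaine: alkoxide of 7 after ylide addition, (R) at the carbinolate carbon (same spatial arrangement as in 11; the descriptor differs only because CH2S outranks CH2OAc) | CC(=O)OC[C@]([O-])(c1ccc(CO[Si](C)(C)C(C)(C)C)cc1O[Si](C)(C)C(C)(C)C)C[S+](C)(C)=O | intermediate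
11 | [(2S)-2-{2-[(tert-butyldimethylsilyl)oxy]-4-{[(tert-butyldimethylsilyl)oxy]methyl}phenyl}oxiran-2-yl]methyl acetate | CC(=O)OC[C@]1(c2ccc(CO[Si](C)(C)C(C)(C)C)cc2O[Si](C)(C)C(C)(C)C)CO1 | intermediate
12 | isobutyric anhydride | CC(C)C(=O)OC(=O)C(C)C | starting material
13 | {4-[(2S)-2-(acetoxymethyl)oxiran-2-yl]-3-(2-methylpropanoyloxy)phenyl}methyl 2-methylpropanoate (CNP0151517.1) | CC(=O)OC[C@]1(c2ccc(COC(=O)C(C)C)cc2OC(=O)C(C)C)CO1 | target

**Totals**
Total step count: 5. Longest linear sequence: 5 steps (1 → 2 → 3 → 7 → 11 → 13).

**Steps most likely to fail**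

1. Step 4. Enantioface discrimination may be insufficient, because the CH2OAc arm is bulkier than the methyl group for which this catalyst type is known to work best. Enolisation of the ketone by the basic ylide or acetyl transfer within the betaine may also erode the yield. The fallback sets out from 7 and returns to the route at 11. Wittig methylenation (Ph3P=CH2 from Ph3PCH3Br and KN(SiMe3)2, THF, −78 → 0 °C) should give the 2-arylallyl acetate F1. Reduction with i-Bu2AlH (CH2Cl2, −78 °C) frees the allylic alcohol F2 without touching the silyl ethers. Sharpless asymmetric epoxidation (Ti(OiPr)4, D-(−)-diethyl tartrate, t-BuOOH, 4 Å MS, CH2Cl2, −20 °C) should then give the (R)-epoxy alcohol F3. The D-tartrate is chosen by the usual facial rule, with the aryl group standing where the C2 hydrogen of allyl alcohol stands. Acetylation (Ac2O, pyridine, DMAP, 0 °C) changes the descriptor but not the spatial arrangement and delivers 11.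

2. Step 5. Cleavage of the primary silyl ether may stall once fluoride is tied up by the anhydride, or the transient ortho-phenoxide may ionise or open the oxirane before it is acylated. The fallback sets out from 11 and returns at 13, replacing the one-pot exchange by a staged sequence. One equivalent of Bu4NF at −78 °C in the presence of isobutyric anhydride should exchange only the aryl silyl ether, giving the aryl isobutyrate F4 with the benzylic silyl ether intact. Buffered fluoride (HF·pyridine with excess pyridine, THF, 0 °C) then frees the benzylic alcohol F5 with no phenoxide present. Isobutyric anhydride with Et3N and catalytic DMAP in CH2Cl2 completes 13.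

3. Step 3. Anionic O→C silyl migration (retro-Brook type) in the ortho-lithiated aryl silyl ether may occur before zinc is introduced, or acylation of the hindered arylzinc may be slow. The fallback sets out from 3 and returns at 7 without any aryl anion. Stille coupling with tributyl(1-ethoxyvinyl)stannane (Pd(PPh3)4, toluene, 100 °C) should give the aryl enol ether F6. N-Bromosuccinimide in THF/H2O at 0 °C converts it into the bromomethyl ketone F7. Displacement of bromide with acetate (AcOH, Et3N, acetone, rt) gives 7.

**Further compounds**
F1 | step 4 | 2-{2-[(tert-butyldimethylsilyl)oxy]-4-{[(tert-butyldimethylsilyl)oxy]methyl}phenyl}prop-2-en-1-yl acetate | CC(=O)OCC(=C)c1ccc(CO[Si](C)(C)C(C)(C)C)cc1O[Si](C)(C)C(C)(C)C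
F2 | step 4 | 2-{2-[(tert-butyldimethylsilyl)oxy]-4-{[(tert-butyldimethylsilyl)oxy]methyl}phenyl}prop-2-en-1-ol | OCC(=C)c1ccc(CO[Si](C)(C)C(C)(C)C)cc1O[Si](C)(C)C(C)(C)C
F3 | step 4 | [(2R)-2-{2-[(tert-butyldimethylsilyl)oxy]-4-{[(tert-butyldimethylsilyl)oxy]methyl}phenyl}oxiran-2-yl]methanol | OC[C@]1(c2ccc(CO[Si](C)(C)C(C)(C)C)cc2O[Si](C)(C)C(C)(C)C)CO1
F4 | step 5 | 2-[(2S)-2-(acetoxymethyl)oxiran-2-yl]-5-{[(tert-butyldimethylsilyl)oxy]methyl}phenyl 2-methylpropanoate | CC(=O)OC[C@]1(c2ccc(CO[Si](C)(C)C(C)(C)C)cc2OC(=O)C(C)C)CO1
F5 | step 5 | 2-[(2S)-2-(acetoxymethyl)oxiran-2-yl]-5-(hydroxymethyl)phenyl 2-methylpropanoate | CC(=O)OC[C@]1(c2ccc(CO)cc2OC(=O)C(C)C)CO1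
F6 | step 3 | tert-butyl{[3-(tert-butyldimethylsilyloxy)-4-(1-ethoxyethenyl)phenyl]methoxy}dimethylsilane | CCOC(=C)c1ccc(CO[Si](C)(C)C(C)(C)C)cc1O[Si](C)(C)C(C)(C)C
F7 | step 3 | 2-bromo-1-{2-[(tert-butyldimethylsilyl)oxy]-4-{[(tert-butyldimethylsilyl)oxy]methyl}phenyl}ethan-1-one | BrCC(=O)c1ccc(CO[Si](C)(C)C(C)(C)C)cc1O[Si](C)(C)C(C)(C)C
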